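Cuts, in retrosynthetic order: the four O–CH3 bonds of a tetramethyl ether; the two C2'–Br bonds of outer rings A and C (C1' = ether carbon, C4' = hydroxyl carbon); the six C–Br bonds at C3'/C5' of rings A and C and at C3/C6 of central ring B; the two C4'–O bonds (back to C4'–CHO); and the two O–C1' diaryl ether bonds.
Forward: no ring is built, since all three benzene rings are bought. Reduced 2,5-dimethoxy-1,4-benzoquinone (ring B) is joined to two 4-fluorobenzaldehyde units in one double SNAr. The formyl groups are then exchanged for hydroxyls, six bromines enter by electrophilic substitution, the phenols are methylated, the last two bromines enter through magnesiation, and BBr3 frees the four hydroxyls.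
Enabling feature: C2' is ortho to the ether oxygen on C1' but meta to the oxygen on C4', so electrophilic bromine is not sent there. In the hexabromide, C2'–H (= C6'–H) lies between the C1' oxygen and the C3' (C5') bromine and is the only kind of ring hydrogen left, because ring B is fully substituted. It is therefore the one site a hindered magnesium amide can deprotonate.
Stereochemistry: the target has no stereocentre and no double-bond geometry, so nothing has to be controlled.

Key step: step 6

Assumption: rotation about the aryl–oxygen bonds is taken as fast at room temperature. The octabromides then do not exist as separable atropisomers, and metalation at C2' or at C6' of either outer ring leads to the same compound.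

Step 1
Reactants: 1 2,5-dimethoxy-1,4-benzoquinone
Product: 2 2,5-dimethoxybenzene-1,4-diol
Conditions: Na2S2O4 (excess), THF/H2O, rt, Ar
Reagents that add atoms: none
Why: Dithionite reduction of a 1,4-benzoquinone to its hydroquinone is fast in a two-phase medium and leaves the methoxy groups untouched.

Step 2
Reactants: 2 2,5-dimethoxybenzene-1,4-diol; 3 4-fluorobenzaldehyde (2.4 equiv)
Product: 4 4,4'-[(2,5-dimethoxy-1,4-phenylene)bis(oxy)]dibenzaldehyde
Conditions: K2CO3 (3 equiv), degassed DMF, 120 °C, Ar
Reagents that add atoms: none
Why: In this twofold nucleophilic aromatic substitution (SNAr) the para-formyl group stabilises the Meisenheimer adduct and fluoride leaves readily, a reaction type well established for hydroquinones with 4-fluorobenzaldehyde, and exclusion of air keeps the electron-rich bis-phenoxide from reverting to 1.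

Step 3
Reactants: 4 4,4'-[(2,5-dimethoxy-1,4-phenylene)bis(oxy)]dibenzaldehyde
Product: 6 4,4'-[(2,5-dimethoxy-1,4-phenylene)bis(oxy)]diphenol, via bis-formate 5 (not isolated)
Conditions: mCPBA (2.6 equiv), CH2Cl2, 0 °C → rt; then K2CO3 (cat.), MeOH, rt
Reagents that add atoms: mCPBA (3-chloroperoxybenzoic acid), O=C(OO)c1cccc(Cl)c1
Why: In this Baeyer–Villiger oxidation (the peracid variant of the Dakin reaction, chosen because the alkaline H2O2 version needs a free ortho or para hydroxyl) the para-aryloxy-substituted aryl group migrates in preference to hydride, and the labile aryl formates are cleaved by base-catalysed transesterification.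

Step 4
Reactants: 6 4,4'-[(2,5-dimethoxy-1,4-phenylene)bis(oxy)]diphenol
Product: 7 4,4'-[(2,5-dibromo-3,6-dimethoxy-1,4-phenylene)bis(oxy)]bis(2,6-dibromophenol)
Conditions: Br2 (6.3 equiv), AcOH/CH2Cl2, 0 °C → rt, dark
Reagents that add atoms: bromine, BrBr
Why: Electrophilic aromatic bromination follows the oxygen donors to both positions ortho to each free C4' hydroxyl (its para position is blocked) and to the two remaining C–H positions of the tetraoxygenated ring B, whereas C2'/C6', meta to the hydroxyl on a ring that already carries two bromines, should stay untouched at this stoichiometry.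

Step 5
Reactants: 7 4,4'-[(2,5-dibromo-3,6-dimethoxy-1,4-phenylene)bis(oxy)]bis(2,6-dibromophenol)
Product: 8 1,4-dibromo-2,5-dimethoxy-3,6-bis(3,5-dibromo-4-methoxyphenoxy)benzene
Conditions: MeI (excess), K2CO3, DMF, rt → 40 °C
Reagents that add atoms: iodomethane, CI
Why: Williamson O-methylation of acidic 2,6-dibromophenols with the small electrophile MeI is reliable, and it removes the two protons that would otherwise consume the amide base of step 6.

Step 6
Reactants: 8 1,4-dibromo-2,5-dimethoxy-3,6-bis(3,5-dibromo-4-methoxyphenoxy)benzene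
Product: 10 1,4-dibromo-2,5-dimethoxy-3,6-bis(2,3,5-tribromo-4-methoxyphenoxy)benzene, via twofold arylmagnesium chloride 9 (not isolated)
Conditions: TMPMgCl·LiCl (TMP = 2,2,6,6-tetramethylpiperidide, 2.3 equiv), THF, −20 → 0 °C; then BrCl2C–CCl2Br (2.6 equiv), −20 °C → rt
Reagents that add atoms: 1,2-dibromo-1,1,2,2-tetrachloroethane, BrC(Cl)(Cl)C(Cl)(Cl)Br
Why: The hindered amide of TMPMgCl·LiCl, pre-coordinated to the C1' ether oxygen, removes the C2'–H that is acidified inductively by that oxygen and by the C3' bromine, once on ring A and once on ring C, to give 9; each C–Mg bond then attacks a bromine atom of BrCl2C–CCl2Br, which fragments to tetrachloroethene and MgBrCl and so forms the two C2'–Br bonds. The closest known reaction type is the directed magnesiation of halogen- and alkoxy-flanked arene C–H bonds with TMP-magnesium amide/LiCl bases followed by trapping with an electrophilic bromine source. No ring is closed and no stereocentre is created. Site selectivity is secured by the substrate: ring B has no hydrogen, C2'–H and C6'–H are the only aromatic hydrogens, and they are interchanged by rotation about the C1'–O bond, so either choice on either ring leads to the same product. One bromine per ring is secured because the first C–Mg bond loads its ring with negative charge and makes the remaining C6'–H far less acidic while the distant second ring is unaffected; the base is held at little more than two equivalents and the bromine source is added only after metalation, so the more acidic C6'–H of 10 never meets live base. Chemoselectivity rests on the covalent C–Mg bond, which at or below 0 °C resists loss of MgBrCl to an aryne and resists bromine migration (both typical of the aryllithium), and on the amide base, which does not enter Br/Mg exchange with the six C–Br bonds.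

Step 7
Reactants: 10 1,4-dibromo-2,5-dimethoxy-3,6-bis(2,3,5-tribromo-4-methoxyphenoxy)benzene
Product: 12 2,5-dibromo-3,6-bis(2,3,5-tribromo-4-hydroxyphenoxy)benzene-1,4-diol (CNP0163357.0), via tetrakis(dibromoboryl) ether 11 (not isolated)
Conditions: BBr3 (6 equiv), CH2Cl2, −78 °C → rt; then ice/H2O, Ar
Reagents that add atoms: none
Why: In this Lewis acid-mediated aryl methyl ether cleavage BBr3 binds each methoxy oxygen and bromide attacks the methyl carbon in an SN2 step, helped by the ortho substituents that twist the methoxy groups out of conjugation, while the diaryl ether C–O and aryl C–Br bonds offer no sp3 carbon and persist, and hydrolysis under argon frees the four hydroxyls without oxidising the ring B hydroquinone.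

Compound list
1 | 2,5-dimethoxy-1,4-benzoquinone | COC1=CC(=O)C(OC)=CC1=O | starting material
2 | 2,5-dimethoxybenzene-1,4-diol | COc1cc(O)c(OC)cc1O | intermediate
3 | 4-fluorobenzaldehyde | O=Cc1ccc(F)cc1 | starting material
4 | 4,4'-[(2,5-dimethoxy-1,4-phenylene)bis(oxy)]dibenzaldehyde | COc1cc(Oc2ccc(C=O)cc2)c(OC)cc1Oc1ccc(C=O)cc1 | intermediate
5 | [(2,5-dimethoxy-1,4-phenylene)bis(oxy)]di-4,1-phenylene diformate (bis-formate, not isolated) | COc1cc(Oc2ccc(OC=O)cc2)c(OC)cc1Oc1ccc(OC=O)cc1 | intermediate
6 | 4,4'-[(2,5-dimethoxy-1,4-phenylene)bis(oxy)]diphenol | COc1cc(Oc2ccc(O)cc2)c(OC)cc1Oc1ccc(O)cc1 | intermediate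
7 | 4,4'-[(2,5-dibromo-3,6-dimethoxy-1,4-phenylene)bis(oxy)]bis(2,6-dibromophenol) | COc1c(Br)c(Oc2cc(Br)c(O)c(Br)c2)c(OC)c(Br)c1Oc1cc(Br)c(O)c(Br)c1 | intermediate
8 | 1,4-dibromo-2,5-dimethoxy-3,6-bis(3,5-dibromo-4-methoxyphenoxy)benzene | COc1c(Br)cc(Oc2c(OC)c(Br)c(Oc3cc(Br)c(OC)c(Br)c3)c(OC)c2Br)cc1Br | intermediate
9 | twofold arylmagnesium chloride of 8, one C2'–MgCl on ring A and one on ring C (not isolated) | COc1c(Br)cc(Oc2c(OC)c(Br)c(Oc3cc(Br)c(OC)c(Br)c3[Mg]Cl)c(OC)c2Br)c([Mg]Cl)c1Br | intermediate
10 | 1,4-dibromo-2,5-dimethoxy-3,6-bis(2,3,5-tribromo-4-methoxyphenoxy)benzene | COc1c(Br)cc(Oc2c(OC)c(Br)c(Oc3cc(Br)c(OC)c(Br)c3Br)c(OC)c2Br)c(Br)c1Br | intermediate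
11 | tetrakis(dibromoboryl) ether of 12 (not isolated) | BrB(Br)Oc1c(Br)cc(Oc2c(OB(Br)Br)c(Br)c(Oc3cc(Br)c(OB(Br)Br)c(Br)c3Br)c(OB(Br)Br)c2Br)c(Br)c1Br | intermediate
12 | 2,5-dibromo-3,6-bis(2,3,5-tribromo-4-hydroxyphenoxy)benzene-1,4-diol | Oc1c(Br)cc(Oc2c(O)c(Br)c(Oc3cc(Br)c(O)c(Br)c3Br)c(O)c2Br)c(Br)c1Br | target

Total step count: 7. Longest linear sequence: 7 steps (1 → 12).

Steps most likely to fail

Step 6.
- **What may go wrong:** The second deprotonation may be sluggish or incomplete, or one ring may be metalated twice. If the temperature has to be raised, MgBrCl may be lost towards an aryne, or bromine may migrate.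
- **First adjustment:** Switching to the stronger TMP2Mg·2LiCl would be tried first, but that changes only the conditions.
- **Fallback:** The C2' bromine is brought in with the building block instead of by C–H metalation. Setting out from 2, double SNAr with commercial 3-bromo-4-fluorobenzaldehyde (O=Cc1ccc(F)c(Br)c1; K2CO3, DMF) should give 4,4'-[(2,5-dimethoxy-1,4-phenylene)bis(oxy)]bis(3-bromobenzaldehyde) F1.
- mCPBA should convert F1 into [(2,5-dimethoxy-1,4-phenylene)bis(oxy)]bis(3-bromo-4,1-phenylene) diformate F2, which is methanolysed without isolation to 4,4'-[(2,5-dimethoxy-1,4-phenylene)bis(oxy)]bis(3-bromophenol) F3.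
- Six equivalents of Br2 should then fill C3' and C5' (both ortho to the free hydroxyl) and C3/C6 of ring B, giving 4,4'-[(2,5-dibromo-3,6-dimethoxy-1,4-phenylene)bis(oxy)]bis(2,3,6-tribromophenol) F4.
- BBr3 should turn F4 into the boryl ether 11, where the route is rejoined, and water then frees 12.

Step 4.
- **What may go wrong:** Excess bromine may oxidise the electron-rich ring B or the 4-aryloxyphenol units to quinones with loss of an aryl ether. The reaction may also stall before the sixth bromine has entered.
- **Fallback:** The two kinds of bromination are separated. Setting out from 4, whose outer rings are deactivated by the formyl groups, Br2 in AcOH should brominate ring B alone to give 4,4'-[(2,5-dibromo-3,6-dimethoxy-1,4-phenylene)bis(oxy)]dibenzaldehyde F5.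
- mCPBA should give [(2,5-dibromo-3,6-dimethoxy-1,4-phenylene)bis(oxy)]di-4,1-phenylene diformate F6, and methanolysis should give 4,4'-[(2,5-dibromo-3,6-dimethoxy-1,4-phenylene)bis(oxy)]diphenol F7.
- Ring B is by then fully substituted and much harder to oxidise, so four equivalents of Br2 at 0 °C should suffice for the positions ortho to the hydroxyls. The route is rejoined at 7.

Step 2.
- **What may go wrong:** Traces of air may re-oxidise the hydroquinone bis-phenoxide at the temperature needed, and the reaction may stall after the first ether bond.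
- **Fallback:** A masked nucleophile is used. Setting out from 2, heating with HN(SiMe3)2 should give the air-stable 1,4-dimethoxy-2,5-bis(trimethylsilyloxy)benzene F8.
- With catalytic CsF in DMF and 3, fluoride opens each O–Si bond only as fast as the phenoxide is consumed by SNAr, and the fluoride displaced from 3 carries the chain. The silicon leaves as volatile fluorosilane, and the route is rejoined at 4.

Further compounds
F1 | step 6 | 4,4'-[(2,5-dimethoxy-1,4-phenylene)bis(oxy)]bis(3-bromobenzaldehyde) | COc1cc(Oc2ccc(C=O)cc2Br)c(OC)cc1Oc1ccc(C=O)cc1Br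
F2 | step 6 | [(2,5-dimethoxy-1,4-phenylene)bis(oxy)]bis(3-bromo-4,1-phenylene) diformate | COc1cc(Oc2ccc(OC=O)cc2Br)c(OC)cc1Oc1ccc(OC=O)cc1Br
F3 | step 6 | 4,4'-[(2,5-dimethoxy-1,4-phenylene)bis(oxy)]bis(3-bromophenol) | COc1cc(Oc2ccc(O)cc2Br)c(OC)cc1Oc1ccc(O)cc1Br
F4 | step 6 | 4,4'-[(2,5-dibromo-3,6-dimethoxy-1,4-phenylene)bis(oxy)]bis(2,3,6-tribromophenol) | COc1c(Br)c(Oc2cc(Br)c(O)c(Br)c2Br)c(OC)c(Br)c1Oc1cc(Br)c(O)c(Br)c1Br
F5 | step 4 | 4,4'-[(2,5-dibromo-3,6-dimethoxy-1,4-phenylene)bis(oxy)]dibenzaldehyde | COc1c(Br)c(Oc2ccc(C=O)cc2)c(OC)c(Br)c1Oc1ccc(C=O)cc1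
F6 | step 4 | [(2,5-dibromo-3,6-dimethoxy-1,4-phenylene)bis(oxy)]di-4,1-phenylene diformate | COc1c(Br)c(Oc2ccc(OC=O)cc2)c(OC)c(Br)c1Oc1ccc(OC=O)cc1
F7 | step 4 | 4,4'-[(2,5-dibromo-3,6-dimethoxy-1,4-phenylene)bis(oxy)]diphenol | COc1c(Br)c(Oc2ccc(O)cc2)c(OC)c(Br)c1Oc1ccc(O)cc1
F8 | step 2 | 1,4-dimethoxy-2,5-bis(trimethylsilyloxy)benzene | COc1cc(O[Si](C)(C)C)c(OC)cc1O[Si](C)(C)C
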